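**Retrosynthetic overview**
1. The last bond made is ring A C3–CH2 (C3 lies between C2–OH and C4=O of the 2-hydroxy-5-methoxy-6-methyl-1,4-benzoquinone). It is cut to hydroxyquinone 17 and aldehyde 12, joined by organocatalytic reductive alkylation.
2. The strategy rests on ring B: a 2,5-dihydroxy-1,4-benzoquinone is the bis-enol of a cyclohexane-1,2,4,5-tetraone, and its only non-oxygenated atoms, C3 (methyl) and C6 (chain), are para. Cutting C3–C4 and C5–C6 gives C4/C5 from diethyl oxalate 8 and C3–C2–C1–C6 from the 1,2-diketone 7.
3. Diketone 7 comes from ω-pentadecalactone 1 and lithiated 2-ethyl-1,3-dithiane (a propionyl anion equivalent); the chain end is carried as a 1,3-dioxolane.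
4. Hydroxyquinone 17 comes from 3-methoxy-2-methylphenol 13 by Teuber oxidation, Thiele–Winter acetoxylation and hydrolysis/oxidation.
5. Ring order: ring A is taken intact from the aromatic pool, ring B is the only ring built (step 5), and the two rings are joined last (step 10).

Key step: step 5

Remark: the target has no stereocentre and is handled in the quinone tautomers of its SMILES. The chain end is kept at the aldehyde oxidation level (as a dioxolane) through ring B formation, so that no alcohol has to be oxidised next to the free dihydroxyquinone.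

**Route**

Step 1
Reactants: 1 ω-pentadecalactone; 2 2-ethyl-1,3-dithiane
Product: 4 1-(2-ethyl-1,3-dithian-2-yl)-15-hydroxypentadecan-1-one, via 2-ethyl-2-lithio-1,3-dithiane 3 (not isolated)
Conditions: 2 (2.2 equiv), n-BuLi (2.2 equiv), THF, −30 °C; then 1, −78 → 0 °C; H2O
Reagents that add atoms: none
Why: Corey–Seebach acylation, in which the dithianyl anion 3 opens the lactone by acyl substitution and the hindered α,α-dithio ketone is enolised by the second equivalent of 3 rather than attacked again, so the reaction should stop at the ketone.

Step 2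
Reactants: 4 1-(2-ethyl-1,3-dithian-2-yl)-15-hydroxypentadecan-1-one
Product: 5 15-(2-ethyl-1,3-dithian-2-yl)-15-oxopentadecanal
Conditions: Dess–Martin periodinane, CH2Cl2, rt
Reagents that add atoms: none
Why: Dess–Martin oxidation of the primary alcohol to the aldehyde under near-neutral conditions that should leave the dithiane sulfur atoms and the ketone untouched.

Step 3
Reactants: 5 15-(2-ethyl-1,3-dithian-2-yl)-15-oxopentadecanal
Product: 6 14-(1,3-dioxolan-2-yl)-1-(2-ethyl-1,3-dithian-2-yl)tetradecan-1-one
Conditions: HOCH2CH2OH, PPTS (cat.), benzene, reflux, Dean–Stark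
Reagents that add atoms: ethylene glycol, OCCO
Why: acid-catalysed acetalisation with azeotropic removal of water is selective for the unhindered aldehyde, because the ketone next to the quaternary dithiane carbon does not ketalise and the dithiane is stable to PPTS.

Step 4
Reactants: 6 14-(1,3-dioxolan-2-yl)-1-(2-ethyl-1,3-dithian-2-yl)tetradecan-1-one
Product: 7 17-(1,3-dioxolan-2-yl)heptadecane-3,4-dione
Conditions: PhI(OCOCF3)2 (1.5 equiv), NaHCO3, MeCN/H2O 9:1, 0 °C
Reagents that add atoms: water, O
Why: oxidative dethioacetalisation, in which sulfur attacks the trivalent iodine reagent, the ring opens to a thionium ion that water captures and 1,2-dithiolane is lost to reveal the second carbonyl, while the NaHCO3 buffer should keep the dioxolane intact.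

Step 5
Reactants: 7 17-(1,3-dioxolan-2-yl)heptadecane-3,4-dione; 8 diethyl oxalate
Product: 11 2-[12-(1,3-dioxolan-2-yl)dodecyl]-3,6-dihydroxy-5-methyl-1,4-benzoquinone, via dilithium bis-enolate 9 (not isolated), via acyclic oxalyl Claisen adduct 10 (not isolated)
Conditions: LiN(iPr)2 (2.3 equiv), THF, −78 °C, slow addition of 7; then 8 (1.05 equiv), −78 °C → rt, then 50 °C; cold 0.5 M HCl to pH 2–3
Reagents that add atoms: none
Why: Proposed new method: LiN(iPr)2 removes one proton from each α-methylene of 7 (C2 and C5) to give the lithium-chelated 2,3-dioxido-1,3-diene 9, one terminus of which undergoes Claisen C-acylation by diethyl oxalate (addition, loss of ethoxide) to give 10 as its enolate. After proton shuttling the other α-carbon attacks the remaining ester in a 6-exo-trig Dieckmann-type acylation that closes ring B through the bonds C3–C4 and C5–C6 (quinone numbering), and the resulting cyclohexane-1,2,4,5-tetraone is deprotonated twice by the liberated ethoxide to the dihydroxyquinone dianion, a doubly vinylogous carboxylate that should make the sequence irreversible at the correct oxidation level. The closest known reaction type is the base-mediated double Claisen condensation of diethyl oxalate with dialkyl ketones to cyclopentane-1,2,4-triones; here the two nucleophilic carbons are separated by the 1,2-dicarbonyl unit, so a six-membered ring results. No stereocentre is formed. The step needs C- over O-acylation, cross-Claisen over diketone self-aldol, and ring closure over a second intermolecular acylation; the first two are secured by adding 7 to excess base so that no neutral diketone meets enolate and by the hard lithium counter-ion, the third by using one equivalent of oxalate and by the reversibility of every Claisen event except the last. Regiochemistry is not at issue, because methyl and chain already sit on the two termini of the diketone and either order of acylation gives the same ring.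

Step 6
Reactants: 11 2-[12-(1,3-dioxolan-2-yl)dodecyl]-3,6-dihydroxy-5-methyl-1,4-benzoquinone
Product: 12 13-(2,5-dihydroxy-4-methyl-3,6-dioxocyclohexa-1,4-dien-1-yl)tridecanal
Conditions: 1 M HCl, THF, rt
Reagents that add atoms: water, O
Why: acid-catalysed acetal hydrolysis, run without alcohol so that the dihydroxyquinone, a vinylogous acid stable to aqueous HCl, is not O-alkylated.

Step 7
Reactants: 13 3-methoxy-2-methylphenol
Product: 14 2-methoxy-3-methyl-1,4-benzoquinone
Conditions: (KO3S)2NO (2.2 equiv), KH2PO4, H2O/acetone, rt
Reagents that add atoms: potassium nitrosodisulfonate, [K+].[K+].[O]N(S(=O)(=O)[O-])S(=O)(=O)[O-]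
Why: Teuber oxidation, in which one nitrosodisulfonate radical abstracts the phenolic hydrogen and a second delivers oxygen to the free para position, giving the para-quinone.

Step 8
Reactants: 14 2-methoxy-3-methyl-1,4-benzoquinone
Product: 15 5-methoxy-6-methylbenzene-1,2,4-triyl triacetate
Conditions: Ac2O, H2SO4 (cat.), rt
Reagents that add atoms: acetic anhydride, CC(=O)OC(C)=O
Why: Thiele–Winter acetoxylation, in which the C2 methoxy group makes C4=O a vinylogous ester carbonyl, so acetate should add at C5 (β to the more electrophilic C1=O, para to the methoxy carbon) before aromatisation and peracetylation.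

Step 9
Reactants: 15 5-methoxy-6-methylbenzene-1,2,4-triyl triacetate
Product: 17 5-hydroxy-2-methoxy-3-methyl-1,4-benzoquinone, via 5-methoxy-6-methylbenzene-1,2,4-triol 16 (not isolated)
Conditions: HCl (cat.), MeOH, reflux, N2; concentrate; FeCl3, H2O/EtOAc, rt
Reagents that add atoms: none
Why: acid-catalysed transesterification frees the electron-rich triol 16, which FeCl3 oxidises by two one-electron steps to the hydroxy-para-quinone without touching the aryl methyl ether.

Step 10
Reactants: 12 13-(2,5-dihydroxy-4-methyl-3,6-dioxocyclohexa-1,4-dien-1-yl)tridecanal; 17 5-hydroxy-2-methoxy-3-methyl-1,4-benzoquinone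
Product: 19 2-hydroxy-3-[13-(2,5-dihydroxy-4-methyl-3,6-dioxocyclohexa-1,4-dien-1-yl)tridecyl]-5-methoxy-6-methyl-1,4-benzoquinone (CNP0107579.0), via Knoevenagel alkylidene trione 18 (not isolated)
Conditions: Hantzsch ester (diethyl 2,6-dimethyl-1,4-dihydropyridine-3,5-dicarboxylate, 1.2 equiv), L-proline (20 mol %), CH2Cl2, rt
Reagents that add atoms: none
Why: three-component reductive alkylation (proline-catalysed Knoevenagel condensation, then Hantzsch ester transfer hydrogenation), in which C6–H of 17, the α-carbon of its vinylogous acid, condenses with the aldehyde to 18, which is reduced by conjugate hydride transfer; ring B of 12 has no unsubstituted ring carbon and cannot compete.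

**Compound list**
1 | ω-pentadecalactone (oxacyclohexadecan-2-one) | O=C1CCCCCCCCCCCCCCO1 | starting material
2 | 2-ethyl-1,3-dithiane | CCC1SCCCS1 | starting material
3 | 2-ethyl-2-lithio-1,3-dithiane | CCC1([Li])SCCCS1 | intermediate
4 | 1-(2-ethyl-1,3-dithian-2-yl)-15-hydroxypentadecan-1-one | CCC1(SCCCS1)C(=O)CCCCCCCCCCCCCCO | intermediate
5 | 15-(2-ethyl-1,3-dithian-2-yl)-15-oxopentadecanal | CCC1(SCCCS1)C(=O)CCCCCCCCCCCCCC=O | intermediate
6 | 14-(1,3-dioxolan-2-yl)-1-(2-ethyl-1,3-dithian-2-yl)tetradecan-1-one | CCC1(SCCCS1)C(=O)CCCCCCCCCCCCCC2OCCO2 | intermediate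
7 | 17-(1,3-dioxolan-2-yl)heptadecane-3,4-dione | CCC(=O)C(=O)CCCCCCCCCCCCCC1OCCO1 | intermediate
8 | diethyl oxalate | CCOC(=O)C(=O)OCC | starting material
9 | dilithium 17-(1,3-dioxolan-2-yl)heptadeca-2,4-diene-3,4-bis(olate) | CC=C([O-])C([O-])=CCCCCCCCCCCCCC1OCCO1.[Li+].[Li+] | intermediate
10 | ethyl 18-(1,3-dioxolan-2-yl)-3-methyl-2,4,5-trioxooctadecanoate (present as its lithium enolate; acylation at the other terminus first gives the same ring) | CCOC(=O)C(=O)C(C)C(=O)C(=O)CCCCCCCCCCCCCC1OCCO1 | intermediate
11 | 2-[12-(1,3-dioxolan-2-yl)dodecyl]-3,6-dihydroxy-5-methyl-1,4-benzoquinone | CC1=C(O)C(=O)C(CCCCCCCCCCCCC2OCCO2)=C(O)C1=O | intermediate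
12 | 13-(2,5-dihydroxy-4-methyl-3,6-dioxocyclohexa-1,4-dien-1-yl)tridecanal | CC1=C(O)C(=O)C(CCCCCCCCCCCCC=O)=C(O)C1=O | intermediate
13 | 3-methoxy-2-methylphenol | COc1cccc(O)c1C | starting material
14 | 2-methoxy-3-methyl-1,4-benzoquinone | COC1=C(C)C(=O)C=CC1=O | intermediate
15 | 5-methoxy-6-methylbenzene-1,2,4-triyl triacetate | COc1c(C)c(OC(C)=O)c(OC(C)=O)cc1OC(C)=O | intermediate
16 | 5-methoxy-6-methylbenzene-1,2,4-triol | COc1c(C)c(O)c(O)cc1O | intermediate
17 | 5-hydroxy-2-methoxy-3-methyl-1,4-benzoquinone | COC1=C(C)C(=O)C(O)=CC1=O | intermediate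
18 | 3-[13-(2,5-dihydroxy-4-methyl-3,6-dioxocyclohexa-1,4-dien-1-yl)tridecylidene]-5-methoxy-6-methylcyclohex-5-ene-1,2,4-trione | COC1=C(C)C(=O)C(=O)C(=CCCCCCCCCCCCCC2=C(O)C(=O)C(C)=C(O)C2=O)C1=O | intermediate
19 | 2-hydroxy-3-[13-(2,5-dihydroxy-4-methyl-3,6-dioxocyclohexa-1,4-dien-1-yl)tridecyl]-5-methoxy-6-methyl-1,4-benzoquinone | COC1=C(C)C(=O)C(O)=C(CCCCCCCCCCCCCC2=C(O)C(=O)C(C)=C(O)C2=O)C1=O | target

**Step count**
Total steps: 10. Longest linear sequence: 7 (steps 1–6 and 10); steps 7–9 form the ring A branch.

**Steps most likely to fail**

Step 5. The bis-enolate may be acylated on oxygen, the diketone may self-condense by aldol reaction before it meets the oxalate, or the mono-acylated enolate may take up a second oxalate instead of closing the ring. The fallback builds nothing at ring B and uses known chemistry only; it sets out from 17 and comes back at 12. The vinylogous methyl ester of 17 is hydrolysed (2 M NaOH, 60 °C; then HCl) to 2,5-dihydroxy-3-methyl-1,4-benzoquinone F1. Commercial tridecane-1,13-diol (OCCCCCCCCCCCCCO) is oxidised under Swern conditions to tridecanedial F2. Organocatalytic reductive alkylation of F1 with an excess of F2 (Hantzsch ester, L-proline, CH2Cl2) should alkylate the single free ring carbon of F1 and leave the second aldehyde free, giving 12 directly; steps 1 to 6 are then not needed.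

Step 1. The hindered and basic 2-alkyl dithianyl anion may deprotonate the lactone at its α-carbon instead of adding, or the ketone may take up a second anion. The fallback replaces direct lactone opening by a two-stage acylation; it sets out from 1 and comes back at 4. Aminolysis of 1 with Me(MeO)NH·HCl and iPrMgCl in THF gives 15-hydroxy-N-methoxy-N-methylpentadecanamide F3. Addition of 3 (2.2 equiv, the first consumed by the hydroxyl) then gives a chelated tetrahedral adduct that cannot collapse or enolise before work-up, and releases 4 on quenching.

Step 8. The methyl group on C3 directs acetate to C6, against the methoxy group, so regiochemical leakage would give the isomeric triacetate and later the wrong hydroxyquinone. The fallback fixes the third oxygen by an ortho-formylation; it sets out from 13 and comes back at 15. Magnesium-mediated ortho-formylation (MgCl2, Et3N, paraformaldehyde, MeCN, reflux) can only occur at C6 and gives 2-hydroxy-4-methoxy-3-methylbenzaldehyde F4. Dakin oxidation (H2O2, NaOH) gives 4-methoxy-3-methylbenzene-1,2-diol F5, and Ag2O in ether gives 4-methoxy-3-methyl-1,2-benzoquinone F6. Thiele–Winter acetoxylation of F6 (Ac2O, H2SO4 cat.) should add acetate at C5, the only carbon β to the carbonyl that is not part of the vinylogous ester, with the methyl group no longer on the reacting enone, and gives 15.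

**Further compounds**
F1 | step 5 | 2,5-dihydroxy-3-methyl-1,4-benzoquinone | CC1=C(O)C(=O)C=C(O)C1=O
F2 | step 5 | tridecanedial | O=CCCCCCCCCCCCC=O
F3 | step 1 | 15-hydroxy-N-methoxy-N-methylpentadecanamide | CON(C)C(=O)CCCCCCCCCCCCCCO
F4 | step 8 | 2-hydroxy-4-methoxy-3-methylbenzaldehyde | COc1ccc(C=O)c(O)c1C
F5 | step 8 | 4-methoxy-3-methylbenzene-1,2-diol | COc1ccc(O)c(O)c1C
F6 | step 8 | 4-methoxy-3-methyl-1,2-benzoquinone | COC1=C(C)C(=O)C(=O)C=C1
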